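## Structural features

The target is an azaphilone-type bicycle, a 7,8-dihydro-6H-isochromen-6-one. Its oxygen heterocycle, ring A (O2, C1, C3, C4, C4a, C8a), is fused along C4a–C8a to the carbocycle ring B, which carries the C6 ketone, the C7 tertiary carbinol with its methyl group and the C8 secondary carbinol. C3 of ring A bears the side chain C9(OH)(CH3)–C10H=C11(CH3)–, which ends at C2′ of a 2,3-disubstituted oxolane, ring C, with a methyl group on C3′. There are five stereocentres in three groups: C7 and C8 are neighbours (7S,8R, a trans-diol with the C7 methyl cis to the C8 hydroxyl), C2′ and C3′ are neighbours (2′S,3′S, trans), and C9 (S) stands alone, four bonds from either pair; the C10=C11 alkene is E. Fragile are the cross-conjugated dienone and vinylogous ester of rings A and B (electrophilic at C1, C6 and C8), the α-ketol at C7 between C6 and C8, the tertiary allylic alcohol at C9 and the allylic ether bond C2′–O. The real difficulty is twofold: C9 is a fully substituted carbinol that no neighbouring stereocentre can control and that sits next to a trisubstituted alkene of fixed geometry, and ring B is a dearomatised, doubly oxygenated ring that has to be made late and mildly. The key step exploits the pattern C9(OH)(CH3)–C10H=C11(CH3)–C2′: a methyl group on the alkene carbon next to ring C and a methyl carbinol on the other side are what syn-methylmetalation of a ring C alkyne and addition of the alkenyl metal to a methyl ketone leave behind, and the second substituent of that ketone can carry C3 and C4 for ring A.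

## Logic of the disconnections

28 ⇒ 27. The C8–H bond is cut, so the C8 carbinol goes back to a ketone. A 7-hydroxy-6,8-dione is what dearomatising hydroxylation of a resorcinol-type bicycle delivers directly, and one stereocentre disappears. The forward step must choose C8 over C6 and over conjugate attack at C1, and must bring hydride in on the face of the C7 hydroxyl. Internal delivery from a boron bound to O7 addresses both points.

27 ⇒ 26. The C7–O bond is cut. C7 is the methyl-bearing carbon between the oxygenated carbons C6 and C8, the position that a phenol-hydroxylating flavin enzyme (or a hypervalent iodine reagent) attacks. The gain is large: 26 has no stereocentre in the bicycle and ring B is at the aromatic oxidation level. The demand is face selectivity at C7 that does not depend on the remote side chain, and acceptance of the bulky C3 substituent.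

26 ⇒ 24 (through 25). The O2–C1 bond of ring A is cut together with four protecting groups (two aryl O–CH2OCH3, the dioxolane, O–Si at C9). An aryl aldehyde with an ortho benzyl ketone closes to the benzopyrylium ring by itself in acid, so ring A need not be carried. The demand is that one acid treatment removes all four groups and closes the ring without ionising C9–O or C2′–O.

24 ⇒ 16 + 23. The C4–C4a bond is cut. C4 is the only enolisable carbon of 16, because C9 is quaternary, so an enolate arylation has no regiochemical choice, and the cut separates the chiral side chain from an achiral arene. The demand is a palladium-catalysed coupling of a hindered methyl ketone with an ortho-substituted bromide under base. For that reason the aldehyde is masked as an acetal, the phenols as acetal ethers and the C9 hydroxyl as a silyl ether; the last excludes alkoxide formation and the α-ketol shift that would scramble C9.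

16 ⇒ 15 ⇒ 14. Only functional groups change: the O–Si bond, then the C3 carbonyl goes back to its dimethyl ketal. Hydrolysis is placed before silylation because a silyl triflate would attack the ketal, and because a ketal beside a silyloxy-substituted quaternary carbon would hydrolyse more slowly than the silyl ether survives. The demand is an acid mild enough to spare the tertiary allylic alcohol.

14 ⇒ 9 + 10 + 11. Two skeletal bonds are cut, C11–CH3 and C10–C9. The C11 methyl and the C9 methyl carbinol flank the alkene exactly as a syn-carbometalation followed by a ketone addition would leave them. The gain is three small components, an alkene geometry fixed by mechanism and a C9 centre set by a catalyst. The demands are regio- and syn-selective carbometalation beside an ether oxygen, transfer of the alkenyl and not a methyl group, and discrimination of the two ketone faces. The design answers with an extra equivalent of 10 for the ether oxygen, removal of unused 10 before the transfer, and the large steric difference between the two substituents of 11. Because 9 is volatile it is handled as an assayed solution.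

9 ⇒ 8 ⇒ 6. The C(sp)–Si bond (a protecting group) and the O1′–C5′ bond are cut. Ring C is opened at the primary carbon so that closure is a 5-exo-tet displacement that touches neither stereocentre; the silyl cap keeps the alkyne inert to the borane of the preceding step. The demand is activation of the primary hydroxyl only, since activation of the propargylic one would invert C2′.

6 ⇒ 5 ⇒ 1 + 2. The C5′–O bond is traced to a terminal alkene and the C2′–C3′ bond is cut. An anti relation between a carbinol and a neighbouring methyl-bearing carbon next to a vinyl group is the mark of an (E)-crotyl addition to an aldehyde. The gain is two achiral purchasable compounds. The demand is reagent control of the aldehyde face and a closed transition state for the anti relation.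

23 ⇒ 22 ⇒ 20 ⇒ 18 ⇒ 17. Cut in turn are the acetal C–O bonds, the bond from the formyl carbon C1 to C8a, the C4a–Br bond and the two O–CH2OCH3 bonds. 18 and 20 are mirror-symmetric, which dictates the order: in 18 only one C–H has no ortho substituent, so a sterically governed borylation can go nowhere else, and in 20 the two remaining ring hydrogens are equivalent, so deprotonation has no choice. The demands are that the aryl acetal ethers survive the copper halide step and that the lithiated bromoarene is kept cold.

## Other disconnections considered

Alternative 1: The cut is the C7–C8 bond, which contracts ring B retrosynthetically. In the forward step KN(SiMe3)2 makes the C6 alkoxide of a tertiary acetyl carbinol on a five-membered carbocycle fused to ring A; C8 then shifts from C6 to the acetyl carbon, which becomes C7, and C6 becomes the ketone, giving the bis-silyl ether A1.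
- In its favour: one stereospecific 1,2-shift creates the quaternary C7 carbinol and the C6 ketone, driven by ring enlargement and by the new conjugated carbonyl. C8 is already at the alcohol level, so neither an enzyme nor a late chemoselective reduction is needed; on that point it is better than the chosen plan.
- Against it: C6 carries two ring carbons, C5 (sp2) and C8 (sp3, oxygenated), and either may migrate. The C7 configuration depends on the acetyl rotamer in the transition state. The base can move the silyl group from O8 to the new C7 alkoxide, and α-ketol shifts are reversible. The rearrangement substrate needs a longer and less obvious synthesis than any intermediate of the chosen route.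
- Comparison: structurally this alternative only concerns ring B and would still need the side chain, for which the chosen key step would serve equally; the two are complementary. Mechanistically it relies on substrate control in an anionic shift, where the chosen plan uses an enzyme pocket and internal hydride delivery. Its endgame is shorter (two desilylations from A1), its front end longer; overall no saving is expected.

Alternative 2: The cut is the O1′–C2′ bond of ring C. In the forward step Pd(PPh3)4 ionises the allylic C10–O bond of an acyclic vinyl epoxide and the C5′ hydroxyl attacks C2′ of the π-allyl complex, giving A2 with ring C closed, the C10=C11 alkene in place and the C9 carbinol set free.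
- In its favour: ring, alkene and carbinol arise in one neutral step. C9 would come from an asymmetric epoxidation of an allylic alcohol, a very dependable way to a tertiary C–O centre; on this point it is better than the chosen plan, whose weakest point is face control at C9.
- Against it: the C2′ configuration results from double inversion, so it depends on the epoxide configuration and the alkene geometry of the precursor, and syn/anti isomerisation of the π-allyl complex can erode both it and the alkene geometry. Fully substituted π-allyl termini react slowly. The acyclic precursor needs a long linear synthesis. A2 holds C3 at the alcohol level without C4, so about four further steps are needed before ring A can be attached.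
- Comparison: the chosen plan sets C2′/C3′ first through a closed transition state and forms the alkene stereospecifically; step economy favours it.

Alternative 3: The cut is the C3–C4 bond. The arene A5, held as its α-amino alkoxide with LiN(CH3)CH2CH2N(CH3)2, is lithiated at the ortho methyl group with n-C4H9Li and acylated by the Weinreb amide A4; aqueous CF3CO2H then closes ring A to A3, which is the same compound as 26.
- In its favour: the arene needs no halogen and no acetal step, since the aldehyde is masked in the flask, so this branch is about three steps shorter than the one leading to 23. No palladium is used, and the amide stops cleanly at the ketone. On step count it is the better plan, and on convergence it is the equal.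
- Against it: A4 requires the alkenylation to be run on an α-keto amide or ester instead of 11, a partner whose face bias is less clear. Acylation by an amide flanked by a quaternary silyloxy carbon is slow. Ring lithiation at C5–H can compete with lateral lithiation, and a strongly basic organolithium step is placed late.
- Comparison: a polar carbanion acylation stands against a palladium-catalysed enolate arylation. The chosen plan is better on functional-group tolerance and regiochemical certainty (one enolisable site, a symmetric arene), and both meet at the same intermediate.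

Key step: step 5

Remark on the chemistry: the sense of induction of the two chiral reagents (the isopinocampheylborane of step 1 and the bis(sulfonamide) ligand of step 5) is assigned by analogy with simple aldehydes and aryl methyl ketones; should either prove opposite here, its equally available mirror-image form is used with no other change.

## Route

Step 1
Reactants: 1 3-(trimethylsilyl)propynal; 2 (E)-but-2-ene
Product: 5 (3S,4S)-4-methyl-1-(trimethylsilyl)hex-5-en-1-yn-3-ol, via (E)-crotylpotassium 3 (not isolated), via (E)-crotylbis(isopinocampheyl)borane 4 (not isolated)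
Conditions: 2 (excess), KOt-Bu, n-BuLi, THF, −78 → −45 °C; (−)-Ipc2BOMe [from (+)-α-pinene], −78 °C; BF3·OEt2; 1, −78 °C; NaBO3·4H2O, THF/H2O, rt
Reagents that add atoms: none
Why: Brown crotylboration: the (E)-crotylborane reacts through a chair Zimmerman–Traxler transition state, which gives the anti adduct, and the isopinocampheyl groups are expected to direct attack to the Si face of 1 as in the parent allylboration, so that the future C2′ and C3′ are set as S,S by reagent control; the mild perborate work-up spares the C-silyl alkyne.

Step 2
Reactants: 5 (3S,4S)-4-methyl-1-(trimethylsilyl)hex-5-en-1-yn-3-ol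
Product: 6 (3S,4S)-3-methyl-6-(trimethylsilyl)hex-5-yne-1,4-diol
Conditions: 9-BBN (2.2 equiv), THF, 0 °C → rt; 30% H2O2, aq. NaOAc, 0 °C → rt
Reagents that add atoms: hydrogen peroxide, OO
Why: Hydroboration–oxidation: 9-BBN adds to the monosubstituted alkene with anti-Markovnikov selectivity and much faster than to the silyl-capped internal alkyne (one equivalent is taken up by the free hydroxyl); no stereocentre is touched.

Step 3
Reactants: 6 (3S,4S)-3-methyl-6-(trimethylsilyl)hex-5-yne-1,4-diol
Product: 8 trimethyl{[(2S,3S)-3-methyloxolan-2-yl]ethynyl}silane, via primary tosylate 7 (not isolated)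
Conditions: TsCl (1.05 equiv), Et3N, 4-(dimethylamino)pyridine (cat.), CH2Cl2, 0 °C; solvent exchange to THF; NaH, 0 °C → rt
Reagents that add atoms: none
Why: Selective sulfonylation of the unhindered primary hydroxyl, then Williamson-type 5-exo-tet closure by the propargylic alkoxide at C5′; no C–O bond at a stereocentre is broken, so the anti diol maps onto the trans-2,3-disubstituted oxolane.

Step 4
Reactants: 8 trimethyl{[(2S,3S)-3-methyloxolan-2-yl]ethynyl}silane
Product: 9 (2S,3S)-2-ethynyl-3-methyloxolane
Conditions: K2CO3 (cat.), MeOH, rt; extraction into CH2Cl2, drying (MgSO4, then 4 Å sieves), used as an assayed solution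
Reagents that add atoms: none
Why: Methoxide-induced protodesilylation of the C(sp)–Si bond; the product is volatile, so it is not concentrated to dryness.

Step 5
Reactants: 9 (2S,3S)-2-ethynyl-3-methyloxolane; 10 trimethylaluminium; 11 3,3-dimethoxybutan-2-one
Product: 14 (3S,4E)-2,2-dimethoxy-3-methyl-5-[(2S,3S)-3-methyloxolan-2-yl]hex-4-en-3-ol, via alkenyl(dimethyl)alane 12 (not isolated), via alkenyl(methyl)zinc 13 (not isolated)
Conditions: 10 (2.5 equiv), Cp2ZrCl2 (20 mol%), CH2Cl2, 0 °C → rt; volatiles removed in vacuo; toluene, ZnMe2 (1.2 equiv), −78 → 0 °C; bis(sulfonamide) diol ligand from (1R,2R)-cyclohexane-1,2-diamine and (1S)-camphor-10-sulfonyl chloride, ketones reduced to the exo alcohols (10 mol%), Ti(Oi-Pr)4 (1.2 equiv), 11 (1.0 equiv), 0 °C → rt; aq. KNaC4H4O6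
Reagents that add atoms: none
Why: Zirconium-catalysed methylalumination (Negishi carboalumination): a methylzirconocene cation formed from Cp2ZrCl2 and 10 adds syn across the terminal alkyne of 9 with the methyl on the substituted carbon C11 and the metal on the terminal carbon C10, and Zr-to-Al exchange releases 12 and regenerates the catalyst. Because methyl and metal enter on the same side, the metal at C10 is trans to C2′; exchange to zinc (13) and the carbonyl addition both proceed with retention at the sp2 carbon, so C9 ends cis to the C11 methyl, which is the (E)-alkene. The bis(sulfonamide) diol and Ti(Oi-Pr)4 form a chiral Lewis acid of tetravalent titanium that binds 11 and takes the alkenyl group from 13, an sp2 group being transferred much faster than methyl. The closest known reaction types are carboalumination–transmetalation sequences used for carbonyl alkenylation and the titanium/bis(sulfonamide)-catalysed addition of alkenylzinc reagents to ketones. No ring is closed. The only new stereocentre, C9, is set by the ligand (catalyst control) through delivery to the Si face of the ketone, with the ketal carbon as the large and CH3 as the small substituent; the ring C stereocentres are four bonds away and should not interfere. The selectivities needed are regio- and syn-selectivity of the carbometalation (secured by the terminal alkyne and the branched C2′ substituent, with extra 10 to saturate the ether oxygen), alkenyl over methyl transfer (unused 10 is pumped off before zinc and titanium are added) and face selectivity (steric contrast of CH3 against C(OCH3)2CH3). The neutral tartrate work-up keeps the ketal.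

Step 6
Reactants: 14 (3S,4E)-2,2-dimethoxy-3-methyl-5-[(2S,3S)-3-methyloxolan-2-yl]hex-4-en-3-ol
Product: 15 (3S,4E)-3-hydroxy-3-methyl-5-[(2S,3S)-3-methyloxolan-2-yl]hex-4-en-2-one
Conditions: p-TsOH·H2O (10 mol%), acetone/H2O (10:1), 0 °C → rt
Reagents that add atoms: water, O
Why: Acid-catalysed ketal hydrolysis through the methoxy oxocarbenium ion; C9 cannot ionise readily beside the electron-poor C3, so the tertiary allylic alcohol and its configuration are kept.

Step 7
Reactants: 15 (3S,4E)-3-hydroxy-3-methyl-5-[(2S,3S)-3-methyloxolan-2-yl]hex-4-en-2-one
Product: 16 (3S,4E)-3-methyl-5-[(2S,3S)-3-methyloxolan-2-yl]-3-[(triethylsilyl)oxy]hex-4-en-2-one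
Conditions: Et3SiOTf (1.3 equiv), 2,6-lutidine (2.5 equiv), CH2Cl2, −78 → 0 °C
Reagents that add atoms: triethylsilyl trifluoromethanesulfonate, CC[Si](CC)(CC)OS(=O)(=O)C(F)(F)F
Why: Silylation of a hindered tertiary alcohol with a silyl triflate and a non-nucleophilic pyridine base; the ether prevents alkoxide formation and thus the base-induced α-ketol shift that would scramble C9 in step 12.

Step 8
Reactants: 17 2-methylbenzene-1,3-diol
Product: 18 1,3-bis(methoxymethoxy)-2-methylbenzene
Conditions: NaH (2.4 equiv), MOMCl (2.4 equiv), DMF, 0 °C → rt
Reagents that add atoms: chloromethyl methyl ether, COCCl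
Why: Williamson etherification of both phenoxides; the acetal ethers are stable to base, assist ortho-metalation and fall off in the final acid step.

Step 9
Reactants: 18 1,3-bis(methoxymethoxy)-2-methylbenzene
Product: 20 5-bromo-1,3-bis(methoxymethoxy)-2-methylbenzene, via arylboronic pinacol ester 19 (not isolated)
Conditions: [Ir(OMe)(cod)]2 (1.5 mol%), 4,4′-di-tert-butyl-2,2′-bipyridine (3 mol%), B2pin2 (1.0 equiv), THF, 80 °C; then CuBr2 (3 equiv), MeOH/H2O (1:1), 60 °C
Reagents that add atoms: copper dibromide, [Cu+2].[Br-].[Br-]
Why: Iridium-catalysed aromatic C–H borylation is sterically governed and takes C5, the only C–H without an ortho substituent in the mirror-symmetric arene; copper-mediated ipso-bromodeboronation then replaces boron by bromine without electrophilic attack at the activated ortho positions.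

Step 10
Reactants: 20 5-bromo-1,3-bis(methoxymethoxy)-2-methylbenzene
Product: 22 6-bromo-2,4-bis(methoxymethoxy)-3-methylbenzaldehyde, via ortho-lithiated bromoarene 21 (not isolated)
Conditions: LiN(i-Pr)2 (1.2 equiv), THF, −78 °C; DMF (3 equiv), −78 → −40 °C; aq. NH4Cl
Reagents that add atoms: N,N-dimethylformamide, CN(C)C=O
Why: Directed ortho-lithiation with a lithium amide (no halogen–lithium exchange): the two remaining ring hydrogens are equivalent and each is flanked by Br and OCH2OCH3, so 21 can form at one kind of site only and is formylated by DMF; −78 °C suppresses loss of LiBr to an aryne.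

Step 11
Reactants: 22 6-bromo-2,4-bis(methoxymethoxy)-3-methylbenzaldehyde
Product: 23 2-[6-bromo-2,4-bis(methoxymethoxy)-3-methylphenyl]-1,3-dioxolane
Conditions: Me3SiOCH2CH2OSiMe3 (2 equiv), Me3SiOTf (5 mol%), CH2Cl2, −78 → −20 °C; pyridine quench
Reagents that add atoms: 1,2-bis(trimethylsilyloxy)ethane, C[Si](C)(C)OCCO[Si](C)(C)C
Why: Aprotic acetalisation under Noyori conditions masks the aldehyde against aldol and palladium-mediated side reactions; the cold, non-protic medium spares the aryl acetal ethers.

Step 12
Reactants: 16 (3S,4E)-3-methyl-5-[(2S,3S)-3-methyloxolan-2-yl]-3-[(triethylsilyl)oxy]hex-4-en-2-one; 23 2-[6-bromo-2,4-bis(methoxymethoxy)-3-methylphenyl]-1,3-dioxolane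
Product: 24 (3S,4E)-1-[2-(1,3-dioxolan-2-yl)-3,5-bis(methoxymethoxy)-4-methylphenyl]-3-methyl-5-[(2S,3S)-3-methyloxolan-2-yl]-3-[(triethylsilyl)oxy]hex-4-en-2-one
Conditions: Pd(OAc)2 (5 mol%), 1,1′-bis(di-tert-butylphosphino)ferrocene (6 mol%), NaOt-Bu (2.2 equiv), 23 (1.2 equiv), THF, 65 °C
Reagents that add atoms: none
Why: Palladium-catalysed ketone α-arylation (Buchwald–Hartwig type): oxidative addition of zerovalent palladium to 23, exchange with the sodium enolate of 16, which can form only at the methyl group C4 because C9 is quaternary, and reductive elimination make the C4–C4a bond; the bulky bisphosphine and the ortho substituent disfavour a second arylation.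

Step 13
Reactants: 24 (3S,4E)-1-[2-(1,3-dioxolan-2-yl)-3,5-bis(methoxymethoxy)-4-methylphenyl]-3-methyl-5-[(2S,3S)-3-methyloxolan-2-yl]-3-[(triethylsilyl)oxy]hex-4-en-2-one
Product: 26 8-hydroxy-3-[(2S,3E)-2-hydroxy-4-[(2S,3S)-3-methyloxolan-2-yl]pent-3-en-2-yl]-7-methyl-6H-isochromen-6-one, via ring-open keto aldehyde 25 (not isolated)
Conditions: CF3CO2H/H2O/CH2Cl2 (5:1:5), 0 °C → rt; evaporation; pH 7 phosphate buffer/EtOAc
Reagents that add atoms: none
Why: Aqueous acid hydrolyses the dioxolane, both aryl acetal ethers and the silyl ether to 25, whose ketone oxygen adds to the aldehyde carbon C1 (6-exo-trig) and loses water to the 2-benzopyrylium ion, obtained after buffering as its neutral quinoid form 26; ionisation at C9 is disfavoured by the electron-poor C3 next to it.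

Step 14
Reactants: 26 8-hydroxy-3-[(2S,3E)-2-hydroxy-4-[(2S,3S)-3-methyloxolan-2-yl]pent-3-en-2-yl]-7-methyl-6H-isochromen-6-one
Product: 27 (7R)-7-hydroxy-3-[(2S,3E)-2-hydroxy-4-[(2S,3S)-3-methyloxolan-2-yl]pent-3-en-2-yl]-7-methyl-6H-isochromene-6,8(7H)-dione
Conditions: FAD-dependent monooxygenase (picked from a panel so that 7R is formed; as clarified E. coli lysate), NADP+ (cat.), glucose 6-phosphate, glucose-6-phosphate dehydrogenase, air, potassium phosphate buffer pH 8.0, DMSO (5% v/v), 30 °C
Reagents that add atoms: dioxygen, O=O
Why: Biocatalytic hydroxylative dearomatisation: the flavin C4a-hydroperoxide of the enzyme transfers an electrophilic hydroxyl to C7 of the resorcinol-type substrate (26 equilibrates with ring-open 25 in buffer), and the active site, not the remote side-chain stereocentres, should fix the (7R) configuration; the pyran ring is kept or closes again spontaneously.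

Step 15
Reactants: 27 (7R)-7-hydroxy-3-[(2S,3E)-2-hydroxy-4-[(2S,3S)-3-methyloxolan-2-yl]pent-3-en-2-yl]-7-methyl-6H-isochromene-6,8(7H)-dione
Product: 28 (7S,8R)-7,8-dihydroxy-3-[(2S,3E)-2-hydroxy-4-[(2S,3S)-3-methyloxolan-2-yl]pent-3-en-2-yl]-7-methyl-7,8-dihydro-6H-isochromen-6-one (target)
Conditions: Me4NBH(OAc)3 (4 equiv), MeCN/AcOH (2:1), −30 → 0 °C
Reagents that add atoms: none
Why: Hydroxyl-directed triacetoxyborohydride reduction (Evans–Saksena type): boron binds to the C7 oxygen and hydride is delivered internally to the neighbouring C8 carbonyl on the face that carries C7–O, so the C8 hydroxyl ends trans to the C7 hydroxyl (8R; C7 is unchanged and becomes S only by a change of priorities); C8, a simple vinylogous ester carbonyl, should be more electrophilic than C6, which is deactivated by its oxido-pyrylium character.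

## Compound list

1 | 3-(trimethylsilyl)propynal | C[Si](C)(C)C#CC=O | starting material
2 | (E)-but-2-ene | C/C=C/C | starting material
3 | (E)-crotylpotassium | C/C=C/C[K] | intermediate
4 | (E)-crotylbis(isopinocampheyl)borane, (+)-α-pinene series | C/C=C/CB([C@@H]1C[C@@H]2C[C@H]([C@H]1C)C2(C)C)[C@@H]1C[C@@H]2C[C@H]([C@H]1C)C2(C)C | intermediate
5 | (3S,4S)-4-methyl-1-(trimethylsilyl)hex-5-en-1-yn-3-ol | C[Si](C)(C)C#C[C@@H](O)[C@@H](C)C=C | intermediate
6 | (3S,4S)-3-methyl-6-(trimethylsilyl)hex-5-yne-1,4-diol | C[Si](C)(C)C#C[C@@H](O)[C@@H](C)CCO | intermediate
7 | (3S,4S)-4-hydroxy-3-methyl-6-(trimethylsilyl)hex-5-yn-1-yl 4-methylbenzenesulfonate | C[Si](C)(C)C#C[C@@H](O)[C@@H](C)CCOS(=O)(=O)c1ccc(C)cc1 | intermediate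
8 | trimethyl{[(2S,3S)-3-methyloxolan-2-yl]ethynyl}silane | C[Si](C)(C)C#C[C@H]1OCC[C@@H]1C | intermediate
9 | (2S,3S)-2-ethynyl-3-methyloxolane | C#C[C@H]1OCC[C@@H]1C | intermediate
10 | trimethylaluminium | C[Al](C)C | starting material
11 | 3,3-dimethoxybutan-2-one | CC(=O)C(C)(OC)OC | starting material
12 | dimethyl{(1E)-2-[(2S,3S)-3-methyloxolan-2-yl]prop-1-en-1-yl}alumane | C/C(=C\[Al](C)C)[C@H]1OCC[C@@H]1C | intermediate
13 | methyl{(1E)-2-[(2S,3S)-3-methyloxolan-2-yl]prop-1-en-1-yl}zinc | C/C(=C\[Zn]C)[C@H]1OCC[C@@H]1C | intermediate
14 | (3S,4E)-2,2-dimethoxy-3-methyl-5-[(2S,3S)-3-methyloxolan-2-yl]hex-4-en-3-ol | C/C(=C\[C@](C)(O)C(C)(OC)OC)[C@H]1OCC[C@@H]1C | intermediate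
15 | (3S,4E)-3-hydroxy-3-methyl-5-[(2S,3S)-3-methyloxolan-2-yl]hex-4-en-2-one | C/C(=C\[C@](C)(O)C(C)=O)[C@H]1OCC[C@@H]1C | intermediate
16 | (3S,4E)-3-methyl-5-[(2S,3S)-3-methyloxolan-2-yl]-3-[(triethylsilyl)oxy]hex-4-en-2-one | C/C(=C\[C@](C)(O[Si](CC)(CC)CC)C(C)=O)[C@H]1OCC[C@@H]1C | intermediate
17 | 2-methylbenzene-1,3-diol | Cc1c(O)cccc1O | starting material
18 | 1,3-bis(methoxymethoxy)-2-methylbenzene | COCOc1cccc(OCOC)c1C | intermediate
19 | 2-[3,5-bis(methoxymethoxy)-4-methylphenyl]-4,4,5,5-tetramethyl-1,3,2-dioxaborolane | COCOc1cc(B2OC(C)(C)C(C)(C)O2)cc(OCOC)c1C | intermediate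
20 | 5-bromo-1,3-bis(methoxymethoxy)-2-methylbenzene | COCOc1cc(Br)cc(OCOC)c1C | intermediate
21 | [6-bromo-2,4-bis(methoxymethoxy)-3-methylphenyl]lithium | [Li]c1c(Br)cc(OCOC)c(C)c1OCOC | intermediate
22 | 6-bromo-2,4-bis(methoxymethoxy)-3-methylbenzaldehyde | O=Cc1c(Br)cc(OCOC)c(C)c1OCOC | intermediate
23 | 2-[6-bromo-2,4-bis(methoxymethoxy)-3-methylphenyl]-1,3-dioxolane | COCOc1cc(Br)c(C2OCCO2)c(OCOC)c1C | intermediate
24 | (3S,4E)-1-[2-(1,3-dioxolan-2-yl)-3,5-bis(methoxymethoxy)-4-methylphenyl]-3-methyl-5-[(2S,3S)-3-methyloxolan-2-yl]-3-[(triethylsilyl)oxy]hex-4-en-2-one | C/C(=C\[C@](C)(O[Si](CC)(CC)CC)C(=O)Cc1cc(OCOC)c(C)c(OCOC)c1C1OCCO1)[C@H]1OCC[C@@H]1C | intermediate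
25 | 2,4-dihydroxy-6-{(3S,4E)-3-hydroxy-3-methyl-5-[(2S,3S)-3-methyloxolan-2-yl]-2-oxohex-4-en-1-yl}-3-methylbenzaldehyde | C/C(=C\[C@](C)(O)C(=O)Cc1cc(O)c(C)c(O)c1C=O)[C@H]1OCC[C@@H]1C | intermediate
26 | 8-hydroxy-3-[(2S,3E)-2-hydroxy-4-[(2S,3S)-3-methyloxolan-2-yl]pent-3-en-2-yl]-7-methyl-6H-isochromen-6-one | C/C(=C\[C@](C)(O)C1=CC2=CC(=O)C(C)=C(O)C2=CO1)[C@H]1OCC[C@@H]1C | intermediate
27 | (7R)-7-hydroxy-3-[(2S,3E)-2-hydroxy-4-[(2S,3S)-3-methyloxolan-2-yl]pent-3-en-2-yl]-7-methyl-6H-isochromene-6,8(7H)-dione | C/C(=C\[C@](C)(O)C1=CC2=CC(=O)[C@@](C)(O)C(=O)C2=CO1)[C@H]1OCC[C@@H]1C | intermediate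
28 | (7S,8R)-7,8-dihydroxy-3-[(2S,3E)-2-hydroxy-4-[(2S,3S)-3-methyloxolan-2-yl]pent-3-en-2-yl]-7-methyl-7,8-dihydro-6H-isochromen-6-one | C/C(=C\[C@](C)(O)C1=CC2=CC(=O)[C@@](C)(O)[C@H](O)C2=CO1)[C@H]1OCC[C@@H]1C | target

## Step count and least certain steps

Total step count: 15. Longest linear sequence: 11 (steps 1–7 and 12–15); the arene branch (steps 8–11) joins at step 12.

Step 5 (key step). Most likely to go wrong are methyl transfer in competition with alkenyl transfer, if aluminium and zinc methyl groups remain in excess or the Al-to-Zn exchange is slow, and poor facial selectivity, if the ketal oxygens of 11 or the ring C oxygen chelate zinc or titanium and open an uncatalysed or wrongly organised pathway. The fallback gives up catalyst control. It sets out from 9: the alane 12 is formed as before and quenched with I2 to give the (E)-alkenyl iodide F1. Iodine–lithium exchange with t-BuLi in Et2O at −78 °C gives the alkenyllithium F2, which adds to 11 without face control. Because ring C is already a single enantiomer, the product 14 and its C9 epimer F3 are diastereomers and are separated by chromatography. The route is rejoined at 14, at the cost of about half the material.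

Step 14. The enzyme may accept a substrate with a bulky, hydroxylated C3 substituent only slowly, so that conversion stalls or unspecific oxidation takes over. The fallback is chemical and sets out from 26: in CF3CO2H/CH2Cl2 it is held as the 2-benzopyrylium ion and oxidised at C7 with 2-iodoxybenzoic acid and Bu4NI (cat.). This hydroxylation has no face control, but 27 and the C7 epimer F4 are diastereomers and are separated by chromatography; the route is rejoined at 27.

Step 15. Hydride may be delivered to C6 instead of C8, since both carbonyls flank the C7 hydroxyl, or the acid-activated vinylogous ester may be reduced in a conjugate sense at C1. The fallback replaces the chemical hydride by an enzyme: 27 is reduced with an NADPH-dependent ketoreductase selected from a panel for C8 regioselectivity and the (8R) face, with propan-2-ol or glucose as the terminal reductant. It sets out from 27 and arrives directly at 28.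

Step 12. Oxidative addition and enolate transfer may be slow for these two hindered partners, leading to protodebromination of 23. The alkoxide base may also move the silyl group from the C9 oxygen to the enolate oxygen and so open the way to an α-ketol shift that erodes C9. The fallback avoids strong base. It sets out from 16, which is converted with Me3SiOTf and Et3N into the trimethylsilyl enol ether F5. F5 is coupled with 23 using Pd(OAc)2, P(t-Bu)3 and ZnF2/CsF as the fluoride activator, and the route is rejoined at 24.

Step 13. Before all four groups are off, the acid may ionise the allylic C2′–O bond or dehydrate the C9 carbinol, or cleavage of the aryl acetal ethers may stay incomplete. The fallback separates the operations and avoids a strong Brønsted acid. It sets out from 24: Me3SiOTf with 2,2′-bipyridyl in CH2Cl2 at 0 °C, then water, cleaves the aryl methoxymethyl ethers and the dioxolane through pyridinium intermediates and gives the silyl-protected keto aldehyde F6. HF·pyridine in THF/pyridine then removes the silyl ether, and the weakly acidic medium closes ring A; the route is rejoined at 26.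

Step 9. The aryl acetal ethers may be lost in the warm, Lewis-acidic aqueous copper halide medium, after which the free phenol would be brominated in the ring. The fallback carries robust methyl ethers through this stage. It sets out from 17, which is methylated (MeI, K2CO3, acetone) to the dimethyl ether F7. F7 is borylated as in step 9 to the boronic ester F8 and converted with CuBr2 into the bromide F9. BBr3 in CH2Cl2 gives the bromo diphenol F10, and NaH/MOMCl then gives 20, where the route is rejoined.

## Further compounds

F1 | step 5 | (2S,3S)-2-[(1E)-1-iodoprop-1-en-2-yl]-3-methyloxolane | C/C(=C\I)[C@H]1OCC[C@@H]1C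
F2 | step 5 | {(1E)-2-[(2S,3S)-3-methyloxolan-2-yl]prop-1-en-1-yl}lithium | C/C(=C\[Li])[C@H]1OCC[C@@H]1C
F3 | step 5 | (3R,4E)-2,2-dimethoxy-3-methyl-5-[(2S,3S)-3-methyloxolan-2-yl]hex-4-en-3-ol | C/C(=C\[C@@](C)(O)C(C)(OC)OC)[C@H]1OCC[C@@H]1C
F4 | step 14 | (7S)-7-hydroxy-3-[(2S,3E)-2-hydroxy-4-[(2S,3S)-3-methyloxolan-2-yl]pent-3-en-2-yl]-7-methyl-6H-isochromene-6,8(7H)-dione | C/C(=C\[C@](C)(O)C1=CC2=CC(=O)[C@](C)(O)C(=O)C2=CO1)[C@H]1OCC[C@@H]1C
F0 | step 15 | none | none
F5 | step 12 | triethyl({(3S,4E)-3-methyl-5-[(2S,3S)-3-methyloxolan-2-yl]-2-[(trimethylsilyl)oxy]hexa-1,4-dien-3-yl}oxy)silane | C/C(=C\[C@](C)(O[Si](CC)(CC)CC)C(=C)O[Si](C)(C)C)[C@H]1OCC[C@@H]1C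
F6 | step 13 | 2,4-dihydroxy-3-methyl-6-{(3S,4E)-3-methyl-5-[(2S,3S)-3-methyloxolan-2-yl]-2-oxo-3-[(triethylsilyl)oxy]hex-4-en-1-yl}benzaldehyde | C/C(=C\[C@](C)(O[Si](CC)(CC)CC)C(=O)Cc1cc(O)c(C)c(O)c1C=O)[C@H]1OCC[C@@H]1C
F7 | step 9 | 1,3-dimethoxy-2-methylbenzene | COc1cccc(OC)c1C
F8 | step 9 | 2-(3,5-dimethoxy-4-methylphenyl)-4,4,5,5-tetramethyl-1,3,2-dioxaborolane | COc1cc(B2OC(C)(C)C(C)(C)O2)cc(OC)c1C
F9 | step 9 | 5-bromo-1,3-dimethoxy-2-methylbenzene | COc1cc(Br)cc(OC)c1C
F10 | step 9 | 5-bromo-2-methylbenzene-1,3-diol | Cc1c(O)cc(Br)cc1O
A1 | alternative 1 | (7S,8R)-8-[(tert-butyldimethylsilyl)oxy]-7-hydroxy-7-methyl-3-[(2S,3E)-4-[(2S,3S)-3-methyloxolan-2-yl]-2-[(triethylsilyl)oxy]pent-3-en-2-yl]-7,8-dihydro-6H-isochromen-6-one | C/C(=C\[C@](C)(O[Si](CC)(CC)CC)C1=CC2=CC(=O)[C@@](C)(O)[C@H](O[Si](C)(C)C(C)(C)C)C2=CO1)[C@H]1OCC[C@@H]1C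
A2 | alternative 2 | (2S,3E)-1-[(tert-butyldimethylsilyl)oxy]-2-methyl-4-[(2S,3S)-3-methyloxolan-2-yl]pent-3-en-2-ol | C/C(=C\[C@](C)(O)CO[Si](C)(C)C(C)(C)C)[C@H]1OCC[C@@H]1C
A3 | alternative 3 | 8-hydroxy-3-[(2S,3E)-2-hydroxy-4-[(2S,3S)-3-methyloxolan-2-yl]pent-3-en-2-yl]-7-methyl-6H-isochromen-6-one (same compound as 26) | C/C(=C\[C@](C)(O)C1=CC2=CC(=O)C(C)=C(O)C2=CO1)[C@H]1OCC[C@@H]1C
A4 | alternative 3 | (2S,3E)-N-methoxy-N,2-dimethyl-4-[(2S,3S)-3-methyloxolan-2-yl]-2-[(triethylsilyl)oxy]pent-3-enamide | C/C(=C\[C@](C)(O[Si](CC)(CC)CC)C(=O)N(C)OC)[C@H]1OCC[C@@H]1C
A5 | alternative 3 | 2,4-bis(methoxymethoxy)-3,6-dimethylbenzaldehyde | Cc1cc(OCOC)c(C)c(OCOC)c1C=O
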